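**Plan**
1. Retrosynthetic cuts, in order: the two O–Si bonds; the sp2–sp2 single bond of the polyene between the methyl-bearing C=C next to the lactone and the following C=C (Stille); the exocyclic C5=C bond of the lactone (vinylogous aldol condensation); the lactone C2–C3 bond, carbonyl carbon to α-carbon (anionic ring closure); the alkyne–alkene and alkyne–ring bonds (Sonogashira) and the terminal C=C bonds (Takai).
2. Forward: one enol triflate from actinol serves both six-membered rings. On the ring A side the epoxide ring is made first, then the side chain, then the butenolide ring, then the ylidene. On the ring B side a trienylstannane is built. The halves are joined by a Stille coupling and desilylated.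
3. Enabling feature: in the butenolide (O1, C2(=O), C3, C4, C5) the carbonyl carbon C2 has only O1, the carbonyl oxygen and C3 as neighbours, and C3 lies cis to the O1–C5 arm across the endocyclic C3=C4 bond. C2 can therefore be hung on O1 as a carbonate, and the five-membered ring closes when a C3 vinyl anion attacks it.
4. Stereocentres: the carbinol centre of (4R,6R)-actinol becomes C3 of ring A and C3' of ring B; both epoxide carbons of ring A are set together by a Sharpless epoxidation anti to the silyloxy group.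
5. Double bonds: Takai olefination (E), anti hydroalumination–iodination (cis C3=C4 of the ring), carboalumination (E), E1cB elimination (Z-ylidene), Stille couplings (retention).

Key step: step 11

Assumption: the target is taken as drawn, i.e. the all-E polyene with a (Z)-ylidenebutenolide and the (3S,5R,6S)-epoxy end group and (3'R)-acetylenic end group of carotenoid numbering; compounds 1, 10, 25 and 29 are taken as purchasable.
Abbreviations used in names: [ring A] = (1S,4S,6R)-2,2,6-trimethyl-4-(triethylsilyloxy)-7-oxabicyclo[4.1.0]heptan-1-yl; [ring B] = (4R)-2,6,6-trimethyl-4-(triethylsilyloxy)cyclohex-1-en-1-yl.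

**Step 1**
Reactants: 1 (4R,6R)-4-hydroxy-2,2,6-trimethylcyclohexan-1-one (actinol)
Product: 2 (4R,6R)-2,2,6-trimethyl-4-(triethylsilyloxy)cyclohexan-1-one
Conditions: Et3SiCl, imidazole, DMF, 0 °C → rt
Reagents that add atoms: chlorotriethylsilane, CC[Si](Cl)(CC)CC
Why: Silyl ether protection of the unhindered secondary alcohol should be clean and leaves the carbinol stereocentre untouched.

**Step 2**
Reactants: 2 (4R,6R)-2,2,6-trimethyl-4-(triethylsilyloxy)cyclohexan-1-one
Product: 4 (4R)-2,6,6-trimethyl-4-(triethylsilyloxy)cyclohex-1-en-1-yl trifluoromethanesulfonate, via potassium enolate 3 (not isolated)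
Conditions: KN(SiMe3)2, THF, −78 °C; then PhNTf2, −78 → 0 °C; aq. NH4Cl
Reagents that add atoms: N-phenylbis(trifluoromethanesulfonimide), O=S(=O)(N(c1ccccc1)S(=O)(=O)C(F)(F)F)C(F)(F)F
Why: The ketone can enolise only towards the methyl-bearing carbon (the other α-carbon is quaternary), so O-triflation of the enolate should give a single enol triflate; the methyl-bearing stereocentre is erased on purpose.

**Step 3**
Reactants: 4 (4R)-2,6,6-trimethyl-4-(triethylsilyloxy)cyclohex-1-en-1-yl trifluoromethanesulfonate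
Product: 5 methyl (4R)-2,6,6-trimethyl-4-(triethylsilyloxy)cyclohex-1-ene-1-carboxylate
Conditions: Pd(OAc)2 (cat.), PPh3, CO (1 atm), MeOH, Et3N, DMF, 70 °C
Reagents that add atoms: carbon monoxide, [C-]#[O+]; methanol, CO
Why: Palladium-catalysed alkoxycarbonylation (oxidative addition of the triflate to zerovalent palladium, CO insertion, methanolysis) should give the conjugated ester without touching the silyl ether.

**Step 4**
Reactants: 5 methyl (4R)-2,6,6-trimethyl-4-(triethylsilyloxy)cyclohex-1-ene-1-carboxylate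
Product: 6 [(4R)-2,6,6-trimethyl-4-(triethylsilyloxy)cyclohex-1-en-1-yl]methanol
Conditions: i-Bu2AlH, CH2Cl2, −78 → 0 °C; aq. potassium sodium tartrate
Reagents that add atoms: none
Why: 1,2-Reduction of the conjugated ester by the aluminium hydride should stop cleanly at the allylic alcohol.

**Step 5**
Reactants: 6 [(4R)-2,6,6-trimethyl-4-(triethylsilyloxy)cyclohex-1-en-1-yl]methanol
Product: 7 [(1R,4S,6R)-2,2,6-trimethyl-4-(triethylsilyloxy)-7-oxabicyclo[4.1.0]heptan-1-yl]methanol
Conditions: Ti(OiPr)4, D-(−)-diethyl tartrate, t-BuOOH, 4 Å MS, CH2Cl2, −20 °C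
Reagents that add atoms: tert-butyl hydroperoxide, CC(C)(C)OO
Why: Sharpless asymmetric epoxidation: the titanium tartrate bound to the allylic hydroxyl delivers the peroxide oxygen to one face of the tetrasubstituted C=C, and with D-(−)-diethyl tartrate the mnemonic predicts the face anti to the silyloxy group, so both epoxide stereocentres are set together by reagent control on top of the modest steric bias of the ring.

**Step 6**
Reactants: 7 [(1R,4S,6R)-2,2,6-trimethyl-4-(triethylsilyloxy)-7-oxabicyclo[4.1.0]heptan-1-yl]methanol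
Product: 8 (1S,4S,6R)-2,2,6-trimethyl-4-(triethylsilyloxy)-7-oxabicyclo[4.1.0]heptane-1-carbaldehyde
Conditions: (n-Pr4N)RuO4 (cat.), N-methylmorpholine N-oxide, 4 Å MS, CH2Cl2, rt
Reagents that add atoms: none
Why: Ley–Griffith oxidation is non-acidic, so the epoxide should survive, and the aldehyde has a quaternary α-carbon and cannot epimerise.

**Step 7**
Reactants: 8 (1S,4S,6R)-2,2,6-trimethyl-4-(triethylsilyloxy)-7-oxabicyclo[4.1.0]heptane-1-carbaldehyde
Product: 9 (1S,4S,6R)-1-[(E)-2-iodoethenyl]-2,2,6-trimethyl-4-(triethylsilyloxy)-7-oxabicyclo[4.1.0]heptane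
Conditions: CrCl2, CHI3, THF, 0 °C → rt
Reagents that add atoms: iodoform, IC(I)I
Why: Takai olefination should give the (E)-vinyl iodide, E-selectivity being highest for α-branched aldehydes such as this α-quaternary one, under non-basic conditions.

**Step 8**
Reactants: 9 (1S,4S,6R)-1-[(E)-2-iodoethenyl]-2,2,6-trimethyl-4-(triethylsilyloxy)-7-oxabicyclo[4.1.0]heptane; 10 prop-2-yn-1-ol
Product: 11 (4E)-5-[ring A]pent-4-en-2-yn-1-ol
Conditions: Pd(PPh3)2Cl2 (cat.), CuI (cat.), i-Pr2NH, THF, rt
Reagents that add atoms: none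
Why: Sonogashira coupling of an alkenyl iodide proceeds at room temperature with retention of the E geometry and tolerates the free hydroxyl, the epoxide and the silyl ether.

**Step 9**
Reactants: 11 (4E)-5-[ring A]pent-4-en-2-yn-1-ol
Product: 13 (2Z,4E)-3-iodo-5-[ring A]penta-2,4-dien-1-ol, via sodium oxa-aluminacyclopentene 12 (not isolated)
Conditions: NaAlH2(OCH2CH2OMe)2, THF, 0 °C; then I2, THF, −78 → 0 °C
Reagents that add atoms: iodine, II
Why: Alkoxide-directed anti hydroalumination of the propargylic alcohol delivers hydride to C2 and aluminium to C3 inside a five-membered oxa-aluminacycle, and iodinolysis with retention should give the 3-iodide cis to the CH2OH arm, the hindered fully substituted epoxide and the conjugated C=C being left alone.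

**Step 10**
Reactants: 13 (2Z,4E)-3-iodo-5-[ring A]penta-2,4-dien-1-ol
Product: 14 (2Z,4E)-3-iodo-5-[ring A]penta-2,4-dien-1-yl phenyl carbonate
Conditions: PhOC(O)Cl, pyridine, CH2Cl2, 0 °C
Reagents that add atoms: phenyl chloroformate, O=C(Cl)Oc1ccccc1
Why: Acylation of the primary allylic alcohol installs the future lactone carbonyl on O1 as a carbonate whose second alkoxy group (phenoxide) is a good leaving group.

**Step 11**
Reactants: 14 (2Z,4E)-3-iodo-5-[ring A]penta-2,4-dien-1-yl phenyl carbonate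
Product: 17 3-[(E)-2-[ring A]ethenyl]furan-2(5H)-one, via dienyllithium 15 (not isolated), via lithium hemiorthoester alkoxide 16 (not isolated)
Conditions: n-BuLi (1.05 equiv), THF–Et2O, −100 °C; then sat. aq. NH4Cl, −100 °C → rt
Reagents that add atoms: none
Why: Iodine–lithium exchange on the (Z)-dienyl iodide at −100 °C is faster than addition of n-BuLi to the carbonate and gives the C3 dienyllithium 15 with retention of geometry, so the carbanion is held cis to the CH2–O–C(=O)OPh arm. It adds to the carbonate carbonyl in a 5-exo-trig closure, the only ring formed, which creates the C2–C3 bond and the cyclic alkoxide 16; this collapses by loss of phenoxide, a better leaving group by about six pKa units than the primary allylic alkoxide, so the new C–C bond remains the ring-closing bond of the butenolide. The closest known reaction type is the Parham cyclization, the intramolecular acyl substitution of an aryl- or vinyllithium made by halogen–lithium exchange on an ester, carbamate or carbonate. No stereocentre is formed; the cis C3=C4 geometry of the ring is the one installed by the anti hydroalumination of step 9. The step needs chemoselectivity (exchange before carbonyl addition, cyclisation before intermolecular proton transfer or attack on the epoxide or silyl ether), and this is secured by the iodide, the five-membered transition state, the position of lithium gamma to the carbonate oxygen (no β-elimination is possible) and the hindered, fully substituted epoxide. Quenching at −100 °C keeps the acidic C5 methylene of 17 from being deprotonated.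

**Step 12**
Reactants: 10 prop-2-yn-1-ol
Product: 19 (E)-3-iodo-2-methylprop-2-en-1-ol, via alkenylalane 18 (not isolated)
Conditions: AlMe3 (3 equiv), Cp2ZrCl2 (cat.), CH2Cl2, 0 °C → rt; then I2, THF, −30 °C; aq. K2CO3
Reagents that add atoms: trimethylaluminium, C[Al](C)C; iodine, II
Why: Negishi carboalumination adds methyl and aluminium syn across the alkyne, methyl to the internal carbon, and iodinolysis with retention should give the (E)-iodide.

**Step 13**
Reactants: 19 (E)-3-iodo-2-methylprop-2-en-1-ol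
Product: 20 (E)-3-iodo-2-methylprop-2-enal
Conditions: MnO2, CH2Cl2, rt
Reagents that add atoms: none
Why: Manganese dioxide oxidises the allylic alcohol selectively and neutrally, without isomerising the iodoalkene; the volatile aldehyde would be used at once.

**Step 14**
Reactants: 17 3-[(E)-2-[ring A]ethenyl]furan-2(5H)-one; 20 (E)-3-iodo-2-methylprop-2-enal
Product: 24 (5Z)-5-[(2E)-3-iodo-2-methylprop-2-en-1-ylidene]-3-[(E)-2-[ring A]ethenyl]furan-2(5H)-one, via lithium furanolate 21 (not isolated), via lithium aldolate 22 (not isolated), via aldol acetate 23 (not isolated)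
Conditions: 17 and 20, THF, −78 °C, LiN(SiMe3)2 added last; then Ac2O, −78 → 0 °C; then DBU, 0 °C → rt
Reagents that add atoms: none
Why: Vinylogous aldol condensation: the furanolate, generated in the presence of the aldehyde so that it is short-lived, should add through C5 (C3 is blocked by the dienyl group), and E1cB loss of acetate should give the thermodynamically preferred (Z)-ylidene with the alkenyl group cis to the ring oxygen, the two transient stereocentres of 22 and 23 (diastereomer mixture) being erased.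

**Step 15**
Reactants: 4 (4R)-2,6,6-trimethyl-4-(triethylsilyloxy)cyclohex-1-en-1-yl trifluoromethanesulfonate; 25 (2E)-3-methylpent-2-en-4-yn-1-ol
Product: 26 (2E)-3-methyl-5-[ring B]pent-2-en-4-yn-1-ol
Conditions: Pd(PPh3)4 (cat.), CuI (cat.), i-Pr2NH, DMF, 50 °C
Reagents that add atoms: none
Why: Sonogashira coupling of the enol triflate with the terminal enyne forms the ring–alkyne bond and keeps the E geometry of the purchased enynol.

**Step 16**
Reactants: 26 (2E)-3-methyl-5-[ring B]pent-2-en-4-yn-1-ol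
Product: 27 (2E)-3-methyl-5-[ring B]pent-2-en-4-ynal
Conditions: MnO2, CH2Cl2, rt
Reagents that add atoms: none
Why: Selective neutral oxidation of the allylic alcohol to the enynal.

**Step 17**
Reactants: 27 (2E)-3-methyl-5-[ring B]pent-2-en-4-ynal
Product: 28 (1E,3E)-1-iodo-4-methyl-6-[ring B]hexa-1,3-dien-5-yne
Conditions: CrCl2, CHI3, THF, 0 °C → rt
Reagents that add atoms: iodoform, IC(I)I
Why: Takai olefination of the enynal should give mainly the (1E)-dienyl iodide; any minor (1Z) isomer would be removed by chromatography.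

**Step 18**
Reactants: 28 (1E,3E)-1-iodo-4-methyl-6-[ring B]hexa-1,3-dien-5-yne; 29 (E)-1,2-bis(tributylstannyl)ethene
Product: 30 tributyl[(1E,3E,5E)-6-methyl-8-[ring B]octa-1,3,5-trien-7-yn-1-yl]stannane
Conditions: Pd(MeCN)2Cl2 (cat.), DMF, rt, 29 in threefold excess
Reagents that add atoms: none
Why: Stille coupling with an excess of the symmetric distannane suppresses double coupling and retains the geometry of both partners.

**Step 19**
Reactants: 24 (5Z)-5-[(2E)-3-iodo-2-methylprop-2-en-1-ylidene]-3-[(E)-2-[ring A]ethenyl]furan-2(5H)-one; 30 tributyl[(1E,3E,5E)-6-methyl-8-[ring B]octa-1,3,5-trien-7-yn-1-yl]stannane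
Product: 31 (5Z)-5-[(2E,4E,6E,8E)-2,9-dimethyl-11-[ring B]undeca-2,4,6,8-tetraen-10-yn-1-ylidene]-3-[(E)-2-[ring A]ethenyl]furan-2(5H)-one
Conditions: Pd2(dba)3 (cat.), AsPh3, NMP, rt, dark
Reagents that add atoms: none
Why: Stille coupling of the electron-poor dienyl iodide with the trienylstannane under base-free conditions forms the last sp2–sp2 bond with retention of all double-bond geometries and should tolerate the epoxide and the ylidenebutenolide.

**Step 20**
Reactants: 31 (5Z)-5-[(2E,4E,6E,8E)-2,9-dimethyl-11-[ring B]undeca-2,4,6,8-tetraen-10-yn-1-ylidene]-3-[(E)-2-[ring A]ethenyl]furan-2(5H)-one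
Product: 32 (5Z)-5-[(2E,4E,6E,8E)-11-[(4R)-4-hydroxy-2,6,6-trimethylcyclohex-1-en-1-yl]-2,9-dimethylundeca-2,4,6,8-tetraen-10-yn-1-ylidene]-3-[(E)-2-[(1S,4S,6R)-4-hydroxy-2,2,6-trimethyl-7-oxabicyclo[4.1.0]heptan-1-yl]ethenyl]furan-2(5H)-one
Conditions: HF·pyridine, pyridine, THF, 0 °C → rt, dark
Reagents that add atoms: none
Why: Fluoride cleavage of both secondary triethylsilyl ethers under pyridine-buffered conditions is chosen because the epoxide conjugated to the polyene rearranges with acid and the butenolide is base-sensitive.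

**Compound list**
1 | (4R,6R)-4-hydroxy-2,2,6-trimethylcyclohexan-1-one | C[C@H]1C(=O)C(C)(C)C[C@H](O)C1 | starting material
2 | (4R,6R)-2,2,6-trimethyl-4-(triethylsilyloxy)cyclohexan-1-one | C[C@H]1C(=O)C(C)(C)C[C@H](O[Si](CC)(CC)CC)C1 | intermediate
3 | potassium (4R)-2,6,6-trimethyl-4-(triethylsilyloxy)cyclohex-1-en-1-olate | [K+].CC1=C([O-])C(C)(C)C[C@H](O[Si](CC)(CC)CC)C1 | intermediate
4 | (4R)-2,6,6-trimethyl-4-(triethylsilyloxy)cyclohex-1-en-1-yl trifluoromethanesulfonate | CC1=C(OS(=O)(=O)C(F)(F)F)C(C)(C)C[C@H](O[Si](CC)(CC)CC)C1 | intermediate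
5 | methyl (4R)-2,6,6-trimethyl-4-(triethylsilyloxy)cyclohex-1-ene-1-carboxylate | CC1=C(C(=O)OC)C(C)(C)C[C@H](O[Si](CC)(CC)CC)C1 | intermediate
6 | [(4R)-2,6,6-trimethyl-4-(triethylsilyloxy)cyclohex-1-en-1-yl]methanol | CC1=C(CO)C(C)(C)C[C@H](O[Si](CC)(CC)CC)C1 | intermediate
7 | [(1R,4S,6R)-2,2,6-trimethyl-4-(triethylsilyloxy)-7-oxabicyclo[4.1.0]heptan-1-yl]methanol | OC[C@@]12O[C@]1(C)C[C@@H](O[Si](CC)(CC)CC)CC2(C)C | intermediate
8 | (1S,4S,6R)-2,2,6-trimethyl-4-(triethylsilyloxy)-7-oxabicyclo[4.1.0]heptane-1-carbaldehyde | O=C[C@@]12O[C@]1(C)C[C@@H](O[Si](CC)(CC)CC)CC2(C)C | intermediate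
9 | (1S,4S,6R)-1-[(E)-2-iodoethenyl]-2,2,6-trimethyl-4-(triethylsilyloxy)-7-oxabicyclo[4.1.0]heptane | I/C=C/[C@@]12O[C@]1(C)C[C@@H](O[Si](CC)(CC)CC)CC2(C)C | intermediate
10 | prop-2-yn-1-ol | OCC#C | starting material
11 | (4E)-5-[ring A]pent-4-en-2-yn-1-ol | OCC#C/C=C/[C@@]12O[C@]1(C)C[C@@H](O[Si](CC)(CC)CC)CC2(C)C | intermediate
12 | sodium 2,2-bis(2-methoxyethoxy)-3-[(E)-2-[ring A]ethenyl]-2,5-dihydro-1,2-oxaluminol-2-uide | [Na+].COCCO[Al-]1(OCCOC)OCC=C1/C=C/[C@@]12O[C@]1(C)C[C@@H](O[Si](CC)(CC)CC)CC2(C)C | intermediate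
13 | (2Z,4E)-3-iodo-5-[ring A]penta-2,4-dien-1-ol | OC/C=C(\I)/C=C/[C@@]12O[C@]1(C)C[C@@H](O[Si](CC)(CC)CC)CC2(C)C | intermediate
14 | (2Z,4E)-3-iodo-5-[ring A]penta-2,4-dien-1-yl phenyl carbonate | O=C(Oc1ccccc1)OC/C=C(\I)/C=C/[C@@]12O[C@]1(C)C[C@@H](O[Si](CC)(CC)CC)CC2(C)C | intermediate
15 | (2E,4E)-3-lithio-5-[ring A]penta-2,4-dien-1-yl phenyl carbonate | O=C(Oc1ccccc1)OC/C=C(\[Li])/C=C/[C@@]12O[C@]1(C)C[C@@H](O[Si](CC)(CC)CC)CC2(C)C | intermediate
16 | lithium 2-phenoxy-3-[(E)-2-[ring A]ethenyl]-2,5-dihydrofuran-2-olate | [Li+].[O-]C1(Oc2ccccc2)OCC=C1/C=C/[C@@]12O[C@]1(C)C[C@@H](O[Si](CC)(CC)CC)CC2(C)C | intermediate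
17 | 3-[(E)-2-[ring A]ethenyl]furan-2(5H)-one | O=C1OCC=C1/C=C/[C@@]12O[C@]1(C)C[C@@H](O[Si](CC)(CC)CC)CC2(C)C | intermediate
18 | [(E)-3-(dimethylalumanyloxy)-2-methylprop-1-en-1-yl]dimethylalane | C[Al](C)OC/C(C)=C/[Al](C)C | intermediate
19 | (E)-3-iodo-2-methylprop-2-en-1-ol | OC/C(C)=C/I | intermediate
20 | (E)-3-iodo-2-methylprop-2-enal | O=C/C(C)=C/I | intermediate
21 | lithium 3-[(E)-2-[ring A]ethenyl]furan-2-olate | [Li+].[O-]c1occc1/C=C/[C@@]12O[C@]1(C)C[C@@H](O[Si](CC)(CC)CC)CC2(C)C | intermediate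
22 | lithium (2E)-3-iodo-2-methyl-1-[5-oxo-4-[(E)-2-[ring A]ethenyl]-2,5-dihydrofuran-2-yl]prop-2-en-1-olate (diastereomer mixture) | [Li+].[O-]C(/C(C)=C/I)C1OC(=O)C(/C=C/[C@@]23O[C@]2(C)C[C@@H](O[Si](CC)(CC)CC)CC3(C)C)=C1 | intermediate
23 | (2E)-3-iodo-2-methyl-1-[5-oxo-4-[(E)-2-[ring A]ethenyl]-2,5-dihydrofuran-2-yl]prop-2-en-1-yl acetate (diastereomer mixture) | CC(=O)OC(/C(C)=C/I)C1OC(=O)C(/C=C/[C@@]23O[C@]2(C)C[C@@H](O[Si](CC)(CC)CC)CC3(C)C)=C1 | intermediate
24 | (5Z)-5-[(2E)-3-iodo-2-methylprop-2-en-1-ylidene]-3-[(E)-2-[ring A]ethenyl]furan-2(5H)-one | I/C=C(C)/C=C1C=C(/C=C/[C@@]23O[C@]2(C)C[C@@H](O[Si](CC)(CC)CC)CC3(C)C)C(=O)O/1 | intermediate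
25 | (2E)-3-methylpent-2-en-4-yn-1-ol | C#C/C(C)=C/CO | starting material
26 | (2E)-3-methyl-5-[ring B]pent-2-en-4-yn-1-ol | CC1=C(C#C/C(C)=C/CO)C(C)(C)C[C@H](O[Si](CC)(CC)CC)C1 | intermediate
27 | (2E)-3-methyl-5-[ring B]pent-2-en-4-ynal | CC1=C(C#C/C(C)=C/C=O)C(C)(C)C[C@H](O[Si](CC)(CC)CC)C1 | intermediate
28 | (1E,3E)-1-iodo-4-methyl-6-[ring B]hexa-1,3-dien-5-yne | CC1=C(C#C/C(C)=C/C=C/I)C(C)(C)C[C@H](O[Si](CC)(CC)CC)C1 | intermediate
29 | (E)-1,2-bis(tributylstannyl)ethene | CCCC[Sn](CCCC)(CCCC)/C=C/[Sn](CCCC)(CCCC)CCCC | starting material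
30 | tributyl[(1E,3E,5E)-6-methyl-8-[ring B]octa-1,3,5-trien-7-yn-1-yl]stannane | CC1=C(C#C/C(C)=C/C=C/C=C/[Sn](CCCC)(CCCC)CCCC)C(C)(C)C[C@H](O[Si](CC)(CC)CC)C1 | intermediate
31 | (5Z)-5-[(2E,4E,6E,8E)-2,9-dimethyl-11-[ring B]undeca-2,4,6,8-tetraen-10-yn-1-ylidene]-3-[(E)-2-[ring A]ethenyl]furan-2(5H)-one | CC1=C(C#C/C(C)=C/C=C/C=C/C=C(C)/C=C2C=C(/C=C/[C@@]34O[C@]3(C)C[C@@H](O[Si](CC)(CC)CC)CC4(C)C)C(=O)O/2)C(C)(C)C[C@H](O[Si](CC)(CC)CC)C1 | intermediate
32 | (5Z)-5-[(2E,4E,6E,8E)-11-[(4R)-4-hydroxy-2,6,6-trimethylcyclohex-1-en-1-yl]-2,9-dimethylundeca-2,4,6,8-tetraen-10-yn-1-ylidene]-3-[(E)-2-[(1S,4S,6R)-4-hydroxy-2,2,6-trimethyl-7-oxabicyclo[4.1.0]heptan-1-yl]ethenyl]furan-2(5H)-one | CC1=C(C#C/C(C)=C/C=C/C=C/C=C(C)/C=C2C=C(/C=C/[C@@]34O[C@]3(C)C[C@@H](O)CC4(C)C)C(=O)O/2)C(C)(C)C[C@H](O)C1 | target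

**Count**
Total steps: 20. Longest linear sequence: 14 steps (steps 1–11, 14, 19, 20).

**Steps most likely to fail**

Step 14. The furanolate may react through C3 instead of C5, or may release electron density through the dienyl arm and open the allylic epoxide (a vinylogous β-elimination) before it meets the aldehyde. The fallback sets out from 20, 30 and 9 and returns at 31; it attaches the epoxide-bearing side chain last, so that no furanolate ever coexists with the vinyl epoxide. Purchased 3-bromofuran-2(5H)-one F1 would be condensed with 20 (t-BuMe2SiOTf, i-Pr2NEt, CH2Cl2; then DBU) through 3-bromo-2-(tert-butyldimethylsilyloxy)furan F2 and the silylated aldol F3 to give the (Z)-bromo iodo ylidenebutenolide F4. A first Stille coupling with 30 (Pd2(dba)3, AsPh3) at the more reactive alkenyl iodide should give the bromo polyene F5. Iodide 9 would be turned into the ring A alkenylstannane F6 (Bu3SnSnBu3, Pd(PPh3)4), and a second Stille coupling of F5 with F6 at the C3 bromide should give 31. In this variant the lactone is bought, so the ring closure of step 11 is not used.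

Step 9. The aluminium hydride may attack or rearrange the vinyl epoxide, or reduce the enyne further. The fallback sets out from 9 and returns at 13. Sonogashira coupling of 9 with ethyl propiolate (Pd(PPh3)2Cl2, CuI, K2CO3, THF) should give the ynoate F7. Conjugate hydroiodination (NaI, AcOH, rt; anti addition, iodide at the β-carbon cis to the ester) should give the (2Z,4E)-3-iodo dienoate F8. Reduction with i-Bu2AlH at −78 °C should then give 13.

Step 11. n-BuLi may add to the carbonate before the exchange is complete, or unreacted dienyllithium may take a proton from the C5 methylene of the product and give the deiodinated carbonate. The fallback sets out from 13 and returns at 17. Palladium-catalysed carbonylative lactonisation of the (Z)-3-iodoallylic alcohol (Pd(PPh3)2Cl2 cat., CO 1 atm, Et3N, THF, rt) should give 17 directly under neutral conditions that the epoxide and silyl ether tolerate.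

**Further compounds**
F1 | step 14 | 3-bromofuran-2(5H)-one | O=C1OCC=C1Br
F2 | step 14 | 3-bromo-2-(tert-butyldimethylsilyloxy)furan | CC(C)(C)[Si](C)(C)Oc1occc1Br
F3 | step 14 | 3-bromo-5-[(2E)-1-(tert-butyldimethylsilyloxy)-3-iodo-2-methylprop-2-en-1-yl]furan-2(5H)-one | CC(C)(C)[Si](C)(C)OC(/C(C)=C/I)C1OC(=O)C(Br)=C1
F4 | step 14 | (5Z)-3-bromo-5-[(2E)-3-iodo-2-methylprop-2-en-1-ylidene]furan-2(5H)-one | I/C=C(C)/C=C1C=C(Br)C(=O)O/1
F5 | step 14 | (5Z)-3-bromo-5-[(2E,4E,6E,8E)-2,9-dimethyl-11-[ring B]undeca-2,4,6,8-tetraen-10-yn-1-ylidene]furan-2(5H)-one | CC1=C(C#C/C(C)=C/C=C/C=C/C=C(C)/C=C2C=C(Br)C(=O)O/2)C(C)(C)C[C@H](O[Si](CC)(CC)CC)C1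
F6 | step 14 | tributyl[(E)-2-[ring A]ethenyl]stannane | CCCC[Sn](CCCC)(CCCC)/C=C/[C@@]12O[C@]1(C)C[C@@H](O[Si](CC)(CC)CC)CC2(C)C
F7 | step 9 | ethyl (4E)-5-[ring A]pent-4-en-2-ynoate | CCOC(=O)C#C/C=C/[C@@]12O[C@]1(C)C[C@@H](O[Si](CC)(CC)CC)CC2(C)C
F8 | step 9 | ethyl (2Z,4E)-3-iodo-5-[ring A]penta-2,4-dienoate | CCOC(=O)/C=C(\I)/C=C/[C@@]12O[C@]1(C)C[C@@H](O[Si](CC)(CC)CC)CC2(C)C
F0 | step 11 | none | none
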